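**Retrosynthetic overview**

1. Numbering: C1 (quaternary C–Me), C2, C3, C4 (CH–iPr), C5 (ring-fusion C–OH), C6, C7, C8 (=C–Me), C9 (=CH), C10 (CH–O-anisoyl); five-membered ring C1–C5, seven-membered ring C1/C10/C9/C8/C7/C6/C5. The route rests on the allylic ester unit C10(O)–C9H=C8(Me) beside quaternary C1: as its enone it is the one-carbon-enlarged form of a cyclohexanone enol ether C10=C8(Me).
2. C10–O ester ⇐ selective acylation of a cis-1,3-diol ⇐ chelate-controlled reduction of the C10 enone.
3. Seven-membered ring ⇐ six-membered ring: take out C9 (bonds C8–C9 and C9–C10) to reach the C10=C8 silyl enol ether of a cis-hydrindanone. The C8 methyl comes from enolate methylation, because a methyl carried in a symmetric 1,3-dione could only end up at C7.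
4. Five-membered ring: C4–C5 by desymmetrising aldol of a 2,2-disubstituted cyclohexane-1,3-dione (sets C1, C5 and C4); C1–C2 by γ-addition of 2-methylcyclohexane-1,3-dione to pent-3-yn-2-one.
5. Ring order: six-membered ring (bought) → five-membered ring (step 3) → six enlarged to seven (step 9).

Key step: step 9

Assumption 1: the catalyst antipode in step 3 is assumed to be the one that gives the configuration drawn; both enantiomers of the diamine are equally accessible.
Assumption 2: only species made in stoichiometric amount that persist in the flask are numbered as intermediates; short-lived mechanistic species (enamine, oxaphosphetane, radicals) appear in the Why lines only.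

**Route**

Step 1
Reactants: 1 2-methylcyclohexane-1,3-dione; 2 pent-3-yn-2-one
Product: 3 (E)-2-methyl-2-(4-oxopent-2-en-1-yl)cyclohexane-1,3-dione
Conditions: PPh3 (cat.), AcOH/NaOAc (cat.), PhMe, 80 °C
Reagents that add atoms: none
Why: Phosphine-catalysed γ-umpolung addition: PPh3 adds to the ynone, proton shifts give a γ-electrophilic vinylphosphonium that the C-enolate of the dione attacks, and loss of PPh3 should give the E-enone with C1 already quaternary; no stereocentre forms because the dione stays symmetric.

Step 2
Reactants: 3 (E)-2-methyl-2-(4-oxopent-2-en-1-yl)cyclohexane-1,3-dione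
Product: 4 2-methyl-2-(4-oxopentyl)cyclohexane-1,3-dione
Conditions: H2 (1 atm), Pd/C, EtOAc, rt
Reagents that add atoms: none
Why: Catalytic hydrogenation of the conjugated C=C is much faster than reduction of the three ketones, so the saturated triketone should result.

Step 3
Reactants: 4 2-methyl-2-(4-oxopentyl)cyclohexane-1,3-dione
Product: 5 (1S,3aS,7aS)-1-acetyl-7a-hydroxy-3a-methyloctahydro-4H-inden-4-one
Conditions: N1,N1-diethyl-3,3-dimethylbutane-1,2-diamine·TfOH (10 mol %; the enantiomer that delivers the 1S,3aS,7aS ketol), 3-nitrobenzoic acid (10 mol %), DMF, rt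
Reagents that add atoms: none
Why: Enamine-catalysed desymmetrising intramolecular aldol (Hajos–Parrish type, 5-enolexo-exo-trig): the primary amine forms the more substituted enamine at C4, which can only close the five-membered ring onto one of the two enantiotopic ring carbonyls under the hydrogen-bond direction of the catalyst ammonium, so C1 and C5 are set together (cis fusion imposed by the three-carbon tether) and the C4 acetyl lies on the convex face cis to the hydroxyl, which is also the epimer favoured by equilibration through the enamine.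

Step 4
Reactants: 5 (1S,3aS,7aS)-1-acetyl-7a-hydroxy-3a-methyloctahydro-4H-inden-4-one
Product: 6 (1S,3aS,7aS)-1-acetyl-3a-methyl-7a-(trimethylsilyloxy)octahydro-4H-inden-4-one
Conditions: TMS-imidazole, CH2Cl2, rt
Reagents that add atoms: N-(trimethylsilyl)imidazole, C[Si](C)(C)n1ccnc1
Why: O-Silylation of the tertiary hydroxyl with a neutral, strong silyl donor masks the aldol against base-induced retro-aldol cleavage without enolising either ketone; no stereocentre changes.

Step 5
Reactants: 6 (1S,3aS,7aS)-1-acetyl-3a-methyl-7a-(trimethylsilyloxy)octahydro-4H-inden-4-one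
Product: 7 (1R,3aS,7aS)-3a-methyl-1-(prop-1-en-2-yl)-7a-(trimethylsilyloxy)octahydro-4H-inden-4-one
Conditions: Ph3PCH3Br, KOtBu (1.2 equiv ylide), THF, 0 °C → rt
Reagents that add atoms: methyltriphenylphosphonium bromide, C[P+](c1ccccc1)(c1ccccc1)c1ccccc1.[Br-]
Why: Wittig methylenation with a small excess of ylide should take the exposed methyl ketone and spare the C10 ketone, which is flanked by quaternary C1 and screened by C5 and its silyl ether; C4 is not at risk because the cis acetyl epimer is already the more stable one.

Step 6
Reactants: 7 (1R,3aS,7aS)-3a-methyl-1-(prop-1-en-2-yl)-7a-(trimethylsilyloxy)octahydro-4H-inden-4-one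
Product: 8 (1R,3aS,7aS)-1-isopropyl-3a-methyl-7a-(trimethylsilyloxy)octahydro-4H-inden-4-one
Conditions: H2 (1 atm), Pd/C, EtOAc, rt
Reagents that add atoms: none
Why: Catalytic hydrogenation of the 1,1-disubstituted alkene gives the isopropyl group while the hindered ketone and the silyl ether stay intact; no new stereocentre arises.

Step 7
Reactants: 8 (1R,3aS,7aS)-1-isopropyl-3a-methyl-7a-(trimethylsilyloxy)octahydro-4H-inden-4-one
Product: 10 (1R,3aS,7aS)-1-isopropyl-3a,5-dimethyl-7a-(trimethylsilyloxy)octahydro-4H-inden-4-one (both C8 epimers), via lithium enolate 9 (not isolated)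
Conditions: LDA (1.1 equiv), THF, −78 °C; MeI, −78 → 0 °C
Reagents that add atoms: iodomethane, CI
Why: Enolate alkylation: LDA can deprotonate only at C8 because C1 is quaternary, and methylation of the lithium enolate installs the C8 methyl; the C8 configuration does not matter since C8 becomes sp2 in step 8.

Step 8
Reactants: 10 (1R,3aS,7aS)-1-isopropyl-3a,5-dimethyl-7a-(trimethylsilyloxy)octahydro-4H-inden-4-one
Product: 11 (3R,3aS,7aS)-3-isopropyl-6,7a-dimethyl-3a,7-bis(trimethylsilyloxy)-2,3,3a,4,5,7a-hexahydro-1H-indene
Conditions: TMSOTf, Et3N, CH2Cl2, 0 °C → rt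
Reagents that add atoms: trimethylsilyl trifluoromethanesulfonate, C[Si](C)(C)OS(=O)(=O)C(F)(F)F
Why: Silyl enol ether formation by soft enolisation gives the only possible regioisomer, the tetrasubstituted C10=C8 enol ether, and re-silylates any C5–OH freed on the way; the C8 stereocentre is erased.

Step 9
Reactants: 11 (3R,3aS,7aS)-3-isopropyl-6,7a-dimethyl-3a,7-bis(trimethylsilyloxy)-2,3,3a,4,5,7a-hexahydro-1H-indene; 12 diiodomethane
Product: 15 (3R,3aS,8aS)-3a-hydroxy-3-isopropyl-6,8a-dimethyl-2,3,3a,4,5,8a-hexahydroazulen-8(1H)-one, via siloxycyclopropane 13 (not isolated), via β-chloro ketone 14 (not isolated)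
Conditions: (a) Et2Zn, CH2I2, Et2O, 0 °C → reflux, pyridine quench, filter; (b) FeCl3, DMF, 0 °C → rt, then 1 M HCl; (c) NaOAc, MeOH, reflux; crude material carried through (a)–(c)
Reagents that add atoms: none
Why: Furukawa-modified Simmons–Smith methylene transfer from the zinc carbenoid to the electron-rich tetrasubstituted C10=C8 enol ether forms C8–C9 and C9–C10 in a concerted [2+1] (butterfly) closure of cyclopropane 13. Iron(III) chloride turns the silyloxycyclopropane into an iron cyclopropoxide and then an alkoxy radical whose β-scission breaks the internal C8–C10 bond, so the seven-membered ring arises by enlargement (6 → 7) and not by a new closure; chlorine transfer from a second FeCl3 gives chloride 14, and acetate removes HCl by E1cB through the C9 enolate. The closest known reaction type is the Ito–Saegusa one-carbon ring expansion of cycloalkanone silyl enol ethers to 2-cycloalkenones, which covers 2-methyl enol ethers leading to β-methyl enones. No stereocentre is kept from this step (the cyclopropane and chloride centres are transient and used as mixtures), and C1, C4 and C5 are not touched. The step needs internal instead of external bond cleavage, secured by the tertiary ring-enlarged radical at C8 and by strain release, and elimination towards C9, secured because C1 is quaternary and the product is conjugated. The acidic work-up after stage (b) should also remove the tertiary trimethylsilyl ether at C5.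

Step 10
Reactants: 15 (3R,3aS,8aS)-3a-hydroxy-3-isopropyl-6,8a-dimethyl-2,3,3a,4,5,8a-hexahydroazulen-8(1H)-one
Product: 17 (3R,3aS,8S,8aR)-3-isopropyl-6,8a-dimethyl-2,3,4,5,8,8a-hexahydro-1H-azulene-3a,8-diol, via diethylboryl chelate 16 (not isolated)
Conditions: Et2BOMe, THF/MeOH (4:1), rt → −78 °C; NaBH4, −78 °C; AcOH, then MeOH co-evaporation
Reagents that add atoms: none
Why: Narasaka–Prasad reduction: the diethylboryl group bridges the C5 oxygen and the C10 carbonyl oxygen on the face of the angular hydroxyl and activates the ketone for 1,2-attack, so borohydride must enter from the opposite face and the new C10 hydroxyl should end cis to C5–OH and C1–Me (10S by the overview numbering, 8S in the name).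

Step 11
Reactants: 17 (3R,3aS,8S,8aR)-3-isopropyl-6,8a-dimethyl-2,3,4,5,8,8a-hexahydro-1H-azulene-3a,8-diol; 18 4-methoxybenzoyl chloride
Product: 19 (3R,3aS,8S,8aR)-3a-hydroxy-3-isopropyl-6,8a-dimethyl-1,2,3,3a,4,5,8,8a-octahydroazulen-8-yl 4-methoxybenzoate
Conditions: pyridine, DMAP (cat.), CH2Cl2, 0 °C → rt
Reagents that add atoms: none
Why: DMAP-catalysed acylation (Steglich-type acyl transfer) should select the secondary allylic hydroxyl over the tertiary ring-fusion hydroxyl on steric grounds and keeps the C10 configuration.

**Compound list**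

1 | 2-methylcyclohexane-1,3-dione | CC1C(=O)CCCC1=O | starting material
2 | pent-3-yn-2-one | CC#CC(C)=O | starting material
3 | (E)-2-methyl-2-(4-oxopent-2-en-1-yl)cyclohexane-1,3-dione | CC(=O)/C=C/CC1(C)C(=O)CCCC1=O | intermediate
4 | 2-methyl-2-(4-oxopentyl)cyclohexane-1,3-dione | CC(=O)CCCC1(C)C(=O)CCCC1=O | intermediate
5 | (1S,3aS,7aS)-1-acetyl-7a-hydroxy-3a-methyloctahydro-4H-inden-4-one (cis-fused; acetyl, OH and Me on one face; ring ketone = C10) | O=C1CCC[C@]2(O)[C@@H](C(C)=O)CC[C@]12C | intermediate
6 | (1S,3aS,7aS)-1-acetyl-3a-methyl-7a-(trimethylsilyloxy)octahydro-4H-inden-4-one | O=C1CCC[C@]2(O[Si](C)(C)C)[C@@H](C(C)=O)CC[C@]12C | intermediate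
7 | (1R,3aS,7aS)-3a-methyl-1-(prop-1-en-2-yl)-7a-(trimethylsilyloxy)octahydro-4H-inden-4-one | O=C1CCC[C@]2(O[Si](C)(C)C)[C@@H](C(C)=C)CC[C@]12C | intermediate
8 | (1R,3aS,7aS)-1-isopropyl-3a-methyl-7a-(trimethylsilyloxy)octahydro-4H-inden-4-one | O=C1CCC[C@]2(O[Si](C)(C)C)[C@@H](C(C)C)CC[C@]12C | intermediate
9 | lithium enolate of 8 (C10–OLi, C10=C8) | [Li]OC1=CCC[C@]2(O[Si](C)(C)C)[C@@H](C(C)C)CC[C@]12C | intermediate
10 | (1R,3aS,7aS)-1-isopropyl-3a,5-dimethyl-7a-(trimethylsilyloxy)octahydro-4H-inden-4-one (indane C5 = C8, both epimers) | O=C1C(C)CC[C@]2(O[Si](C)(C)C)[C@@H](C(C)C)CC[C@]12C | intermediate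
11 | (3R,3aS,7aS)-3-isopropyl-6,7a-dimethyl-3a,7-bis(trimethylsilyloxy)-2,3,3a,4,5,7a-hexahydro-1H-indene | C[Si](C)(C)OC1=C(C)CC[C@]2(O[Si](C)(C)C)[C@@H](C(C)C)CC[C@]12C | intermediate
12 | diiodomethane | ICI | starting material
13 | siloxycyclopropane: 11 with CH2 (C9) bridging C8 and C10 (both cyclopropane faces) | C[Si](C)(C)OC12CC1(C)CC[C@]3(O[Si](C)(C)C)[C@@H](C(C)C)CC[C@]23C | intermediate
14 | (3R,3aS,8aS)-6-chloro-3a-hydroxy-3-isopropyl-6,8a-dimethyloctahydroazulen-8(1H)-one (both C6 epimers; azulene C6 = C8) | O=C1CC(C)(Cl)CC[C@]2(O)[C@@H](C(C)C)CC[C@]12C | intermediate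
15 | (3R,3aS,8aS)-3a-hydroxy-3-isopropyl-6,8a-dimethyl-2,3,3a,4,5,8a-hexahydroazulen-8(1H)-one | O=C1C=C(C)CC[C@]2(O)[C@@H](C(C)C)CC[C@]12C | intermediate
16 | 3a-O-diethylboryl derivative of 15 (boron coordinated to the C10 carbonyl oxygen) | O=C1C=C(C)CC[C@]2(OB(CC)CC)[C@@H](C(C)C)CC[C@]12C | intermediate
17 | (3R,3aS,8S,8aR)-3-isopropyl-6,8a-dimethyl-2,3,4,5,8,8a-hexahydro-1H-azulene-3a,8-diol | O[C@H]1C=C(C)CC[C@]2(O)[C@@H](C(C)C)CC[C@]12C | intermediate
18 | 4-methoxybenzoyl chloride | COc1ccc(C(Cl)=O)cc1 | starting material
19 | (3R,3aS,8S,8aR)-3a-hydroxy-3-isopropyl-6,8a-dimethyl-1,2,3,3a,4,5,8,8a-octahydroazulen-8-yl 4-methoxybenzoate | COc1ccc(C(=O)O[C@H]2C=C(C)CC[C@]3(O)[C@@H](C(C)C)CC[C@]23C)cc1 | target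

**Step count and risks**

Total step count: 11. Longest linear sequence: 11 steps (1 → 19).

Steps most likely to fail:

Step 9. Methylene transfer to the hindered tetrasubstituted enol ether may be slow, with zinc iodide-induced desilylation competing. The siloxycyclopropane may open by protonolysis to an α,α-dimethyl ketone instead of undergoing oxidative enlargement, and the dehydrochlorination may give alkene isomers. Fallback: from methyl ketone 10, Lewis acid-promoted diazoalkane homologation (TMSCHN2, AlMe3, CH2Cl2, −78 → −20 °C) should insert the carbon on the less substituted C8 side and give the α-silyl cycloheptanone F1. Treatment with 1 M HCl in THF should remove both silyl groups and give the saturated hydroxy cycloheptanone F2. IBX dehydrogenation (DMSO, 70 °C), possible only towards C9, returns to the route at enone 15.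

Step 3. Discrimination between the two enantiotopic ring carbonyls may be poor, ring closure through the ketone enamine may be slow, and the ketol may lose water under amine/acid catalysis. Fallback: from enedione 3 (step 2 is then skipped), copper hydride-catalysed enantioselective reductive aldol cyclisation (Cu(OAc)2 cat., chiral ferrocenyl or biaryl bisphosphine, PhSiH3, PhMe, −20 °C → rt, aqueous NH4F work-up). Conjugate hydride addition gives a copper Z-enolate that adds through a closed transition state to one ring carbonyl and should give the same all-cis ketol, returning at 5; no new compound is formed on the way (F0).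

Step 10. Chelate formation at the hindered tertiary hydroxyl may be incomplete, so that hydride enters unguided and gives the C10 epimer, or conjugate reduction may compete. Fallback: from enone 15, Evans–Saksena reduction (Me4NBH(OAc)3, MeCN/AcOH, −20 °C) delivers hydride intramolecularly from the C5 oxygen and should give the trans-1,3-diol, the 10-epi-diol F3. Mitsunobu esterification of F3 with 4-methoxybenzoic acid (PPh3, DIAD, PhMe, 0 °C → rt) inverts C10 and installs the ester in one operation, returning at target 19.

Further compounds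
F1 | step 9 | α-silyl cycloheptanone: (3R,3aS,8aS)-3-isopropyl-6,8a-dimethyl-7-(trimethylsilyl)-3a-(trimethylsilyloxy)octahydroazulen-8(1H)-one (C6/C7 epimers) | O=C1C([Si](C)(C)C)C(C)CC[C@]2(O[Si](C)(C)C)[C@@H](C(C)C)CC[C@]12C
F2 | step 9 | saturated hydroxy cycloheptanone: (3R,3aS,8aS)-3a-hydroxy-3-isopropyl-6,8a-dimethyloctahydroazulen-8(1H)-one (C6 epimers) | O=C1CC(C)CC[C@]2(O)[C@@H](C(C)C)CC[C@]12C
F0 | step 3 | none | none
F3 | step 10 | 10-epi-diol: (3R,3aS,8R,8aR)-3-isopropyl-6,8a-dimethyl-2,3,4,5,8,8a-hexahydro-1H-azulene-3a,8-diol | O[C@@H]1C=C(C)CC[C@]2(O)[C@@H](C(C)C)CC[C@]12C
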